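**Retrosynthetic overview**

- The side chain comes last: Ru-catalysed Alder-ene coupling of a 1-ethynylcyclohexanol with 2-methylpenta-1,4-dien-3-ol, then Corey–Bakshi–Shibata (CBS) reduction for the side-chain carbinol.
- C4–Br is made by Markovnikov HBr addition to a 4-methylidene group anti to an axial C3–Cl; C3–Cl comes from the C3 allylic alcohol by SN2 inversion; C1 comes from ethynylation of a ketone.
- The only ring is closed in one operation by an anion-relay (3+3) annulation of aldehyde 7 with vinyl bromide 2, which forms C3–C4 and C1–C6.
- Enabling feature: C1 (carbinol) and C3 (CHCl) are 1,3-related. With C1 masked as the carbon of a 2-trimethylsilyl-1,3-dithiane ring and C3 as CHO, the array O–C3–C2–C1–Si permits a 1,4-Brook shift that moves the charge from the C3 alkoxide to C1.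
- Absolute configuration is set by two CBS reductions (steps 5 and 13); the other ring centres follow by substrate control.

Key step: step 4

Remark: ring positions are numbered as in the target throughout (C1 carbinol, C2 CH2, C3 CHCl, C4 C(CH3)Br, C5 and C6 CH2); the four numbered starting materials and all reagents are assumed to be commercially available.

**Route**

Step 1
Reactants: 1 3-bromobut-3-en-1-ol
Product: 2 2-bromo-4-chlorobut-1-ene
Conditions: PPh3, NCS, CH2Cl2, 0 °C to rt
Reagents that add atoms: N-chlorosuccinimide, O=C1CCC(=O)N1Cl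
Why: Appel-type deoxychlorination, in which the alkoxyphosphonium salt of the primary alcohol is displaced by chloride in an SN2 step while the vinyl bromide stays inert.

Step 2
Reactants: 3 1,3-dithiane; 4 2-bromo-1,1-diethoxyethane
Product: 6 [2-(2,2-diethoxyethyl)-1,3-dithian-2-yl]trimethylsilane, via alkylated dithiane 5 (not isolated)
Conditions: n-BuLi, THF, −30 °C; 4, −30 to 0 °C; then n-BuLi, −30 °C; TMSCl, −78 °C to rt
Reagents that add atoms: chlorotrimethylsilane, C[Si](C)(C)Cl
Why: Corey–Seebach alkylation of 2-lithio-1,3-dithiane by the primary bromide, followed in the same flask by a second lithiation at the dithiane carbon and C-silylation, both standard for this acyl-anion equivalent.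

Step 3
Reactants: 6 [2-(2,2-diethoxyethyl)-1,3-dithian-2-yl]trimethylsilane
Product: 7 2-[2-(trimethylsilyl)-1,3-dithian-2-yl]acetaldehyde
Conditions: 1 M HCl, THF, rt
Reagents that add atoms: water, O
Why: Acid hydrolysis of the O,O-acetal, which the S,S-acetal and the C–Si bond should survive, unveils the aldehyde.

Step 4
Reactants: 2 2-bromo-4-chlorobut-1-ene; 7 2-[2-(trimethylsilyl)-1,3-dithian-2-yl]acetaldehyde
Product: 12 9-methylidene-1,5-dithiaspiro[5.5]undecan-8-ol (racemic), via vinyllithium 8 (not isolated), via lithium alkoxide 9 (not isolated), via lithiated dithiane 10 (not isolated), via silyl ether 11 (not isolated)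
Conditions: t-BuLi (2 equiv), Et2O, −78 °C; 7, −78 °C; then THF–HMPA, −78 to 0 °C; 1 M HCl work-up
Reagents that add atoms: none
Why: Proposed new method: bromine–lithium exchange on 2 gives vinyllithium 8, whose 1,2-addition to aldehyde 7 forms the C3–C4 bond and alkoxide 9; because O–C3–C2–C1–Si is a 1,4-array, HMPA triggers a 1,4-Brook rearrangement (C-to-O silyl shift) that unmasks the sulfur-stabilised carbanion 10 at C1, which closes the ring on the primary chloride (C1–C6 bond) to give 11, desilylated on work-up. The closest known reaction types are the alkoxide-triggered anion relay (1,4-Brook shift) of 2-silyl-1,3-dithianes, the intramolecular Corey–Seebach alkylation of 2-lithio-1,3-dithianes by ω-chloroalkyl chains, and annulations with 4-chloro-2-lithiobut-1-ene as a donor–acceptor reagent; merging them into a (3+3) carbocyclisation is the new element. The six-membered ring closes in a 6-exo-tet mode. The C3 carbinol centre is formed without control (racemate) and is set afterwards in step 5; no other stereocentre is created. The step needs silyl migration to outrun 5-exo O-alkylation of alkoxide 9 by the chloride, and exchange at C–Br to outrun attack at C–Cl; the fast-migrating trimethylsilyl group, the late addition of HMPA at −78 °C and the low reactivity of lithium alkoxides and primary chlorides in ether should secure both.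

Step 5
Reactants: 12 9-methylidene-1,5-dithiaspiro[5.5]undecan-8-ol (racemic)
Product: 14 (8S)-9-methylidene-1,5-dithiaspiro[5.5]undecan-8-ol, via enone 13 (not isolated)
Conditions: MnO2, CH2Cl2, rt, filtration; then (R)-2-methyl-CBS-oxazaborolidine (cat.), catecholborane, toluene, −78 °C
Reagents that add atoms: none
Why: Allylic oxidation erases the uncontrolled centre, and CBS reduction of the exocyclic enone (the C=CH2 side acts as the large group) with the (R)-catalyst should give the (S)-carbinol, setting C3 by reagent control and converting the racemate into one enantiomer.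

Step 6
Reactants: 14 (8S)-9-methylidene-1,5-dithiaspiro[5.5]undecan-8-ol
Product: 15 tert-butyl(dimethyl){[(8S)-9-methylidene-1,5-dithiaspiro[5.5]undecan-8-yl]oxy}silane
Conditions: TBSCl, imidazole, DMF, rt
Reagents that add atoms: tert-butyl(chloro)dimethylsilane, CC(C)(C)[Si](C)(C)Cl
Why: Standard silylation of the secondary alcohol, which protects the future β-hydroxy ketone against dehydration and aromatisation and supplies the steric bias needed in step 8.

Step 7
Reactants: 15 tert-butyl(dimethyl){[(8S)-9-methylidene-1,5-dithiaspiro[5.5]undecan-8-yl]oxy}silane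
Product: 16 (3S)-3-{[tert-butyl(dimethyl)silyl]oxy}-4-methylidenecyclohexan-1-one
Conditions: MeI, CaCO3, MeCN–H2O, 45 °C
Reagents that add atoms: water, O
Why: Alkylative dithiane hydrolysis (S-methylation to a sulfonium leaving group, then attack of water) under buffered, non-electrophilic conditions that should spare the exocyclic alkene and the silyl ether.

Step 8
Reactants: 16 (3S)-3-{[tert-butyl(dimethyl)silyl]oxy}-4-methylidenecyclohexan-1-one
Product: 18 (1S,3S)-1-ethynyl-4-methylidenecyclohexane-1,3-diol, via silyl ether 17 (not isolated)
Conditions: ethynylmagnesium bromide, CeCl3, THF, −78 °C; NH4Cl work-up; then TBAF, THF, rt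
Reagents that add atoms: ethynylmagnesium bromide, C#C[Mg]Br
Why: Organocerium 1,2-addition (which suppresses enolisation and β-elimination) should deliver the small alkynyl group to C1 from the face away from the C3 silyloxy group (axial attack on the conformer with equatorial OSi, or equatorial attack on the conformer in which allylic strain holds OSi axial), setting C1 cis to the C3 oxygen; fluoride then removes the silyl group.

Step 9
Reactants: 18 (1S,3S)-1-ethynyl-4-methylidenecyclohexane-1,3-diol
Product: 19 (1S,3R)-3-chloro-1-ethynyl-4-methylidenecyclohexan-1-ol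
Conditions: PPh3, hexachloroacetone, CH2Cl2, −20 to 0 °C
Reagents that add atoms: hexachloroacetone, O=C(C(Cl)(Cl)Cl)C(Cl)(Cl)Cl
Why: Appel-type allylic chlorination with triphenylphosphine and hexachloroacetone, which is known to proceed by SN2 with inversion and without allylic transposition, should turn the (3S)-alcohol into the (3R)-chloride while the hindered tertiary propargylic alcohol stays untouched.

Step 10
Reactants: 19 (1S,3R)-3-chloro-1-ethynyl-4-methylidenecyclohexan-1-ol
Product: 20 (1S,3R,4R)-4-bromo-3-chloro-1-ethynyl-4-methylcyclohexan-1-ol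
Conditions: HBr (anhydrous, 1.1 equiv), CH2Cl2, −78 to −20 °C
Reagents that add atoms: hydrogen bromide, Br
Why: Markovnikov protonation of the exocyclic methylene gives the tertiary C4 cation, and the neighbouring C3–Cl bond, held axial by allylic strain, should bridge one face so that bromide enters axially anti to chlorine, setting C4 with Br trans to Cl and cis to the C1 hydroxyl.

Step 11
Reactants: 21 2-methylprop-2-enal
Product: 22 2-methylpenta-1,4-dien-3-ol (racemic)
Conditions: vinylmagnesium bromide, THF, −78 to 0 °C
Reagents that add atoms: vinylmagnesium bromide, C=C[Mg]Br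
Why: Plain 1,2-addition of a vinyl Grignard reagent to the enal; the carbinol centre is formed racemic and is destroyed again in step 12.

Step 12
Reactants: 20 (1S,3R,4R)-4-bromo-3-chloro-1-ethynyl-4-methylcyclohexan-1-ol; 22 2-methylpenta-1,4-dien-3-ol (racemic)
Product: 23 6-[(1S,3R,4R)-4-bromo-3-chloro-1-hydroxy-4-methylcyclohexyl]-2-methylhepta-1,6-dien-3-one
Conditions: [CpRu(MeCN)3]PF6 (10 mol %), acetone, rt
Reagents that add atoms: none
Why: Ruthenium-catalysed Alder-ene (alkene–alkyne) coupling through a ruthenacyclopentene, in which the fully substituted propargylic carbon should favour the branched 1,1-disubstituted alkene, only the monosubstituted vinyl group of 22 reacts, and β-hydride elimination of the carbinol C–H gives an enol that tautomerises to the ketone; the neutral conditions should tolerate both halides and no stereocentre is formed.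

Step 13
Reactants: 23 6-[(1S,3R,4R)-4-bromo-3-chloro-1-hydroxy-4-methylcyclohexyl]-2-methylhepta-1,6-dien-3-one
Product: 24 (1S,3R,4R)-4-bromo-3-chloro-1-[(5R)-5-hydroxy-6-methylhepta-1,6-dien-2-yl]-4-methylcyclohexan-1-ol
Conditions: (S)-2-methyl-CBS-oxazaborolidine (cat.), catecholborane, toluene, −78 °C
Reagents that add atoms: none
Why: CBS reduction of the isopropenyl ketone (alkenyl group as the large substituent) with the (S)-catalyst should give the (R)-allylic alcohol by reagent control, at a temperature and with a borane that leave the alkenes and the halides alone.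

**Compound list**

1 | 3-bromobut-3-en-1-ol | C=C(Br)CCO | starting material
2 | 2-bromo-4-chlorobut-1-ene | C=C(Br)CCCl | intermediate
3 | 1,3-dithiane | C1CSCSC1 | starting material
4 | 2-bromo-1,1-diethoxyethane | CCOC(CBr)OCC | starting material
5 | 2-(2,2-diethoxyethyl)-1,3-dithiane | CCOC(CC1SCCCS1)OCC | intermediate
6 | [2-(2,2-diethoxyethyl)-1,3-dithian-2-yl]trimethylsilane | CCOC(CC1(SCCCS1)[Si](C)(C)C)OCC | intermediate
7 | 2-[2-(trimethylsilyl)-1,3-dithian-2-yl]acetaldehyde | O=CCC1(SCCCS1)[Si](C)(C)C | intermediate
8 | (4-chlorobut-1-en-2-yl)lithium | [Li]C(=C)CCCl | intermediate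
9 | lithium 5-chloro-3-methylidene-1-[2-(trimethylsilyl)-1,3-dithian-2-yl]pentan-2-olate (racemic) | [Li]OC(CC1(SCCCS1)[Si](C)(C)C)C(=C)CCCl | intermediate
10 | {2-[5-chloro-3-methylidene-2-(trimethylsilyloxy)pentyl]-1,3-dithian-2-yl}lithium (racemic) | [Li]C1(CC(O[Si](C)(C)C)C(=C)CCCl)SCCCS1 | intermediate
11 | trimethyl[(9-methylidene-1,5-dithiaspiro[5.5]undecan-8-yl)oxy]silane (racemic) | C=C1CCC2(CC1O[Si](C)(C)C)SCCCS2 | intermediate
12 | 9-methylidene-1,5-dithiaspiro[5.5]undecan-8-ol (racemic) | C=C1CCC2(CC1O)SCCCS2 | intermediate
13 | 9-methylidene-1,5-dithiaspiro[5.5]undecan-8-one | C=C1CCC2(CC1=O)SCCCS2 | intermediate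
14 | (8S)-9-methylidene-1,5-dithiaspiro[5.5]undecan-8-ol | S1CCCSC12CCC(=C)[C@@H](O)C2 | intermediate
15 | tert-butyl(dimethyl){[(8S)-9-methylidene-1,5-dithiaspiro[5.5]undecan-8-yl]oxy}silane | S1CCCSC12CCC(=C)[C@@H](O[Si](C)(C)C(C)(C)C)C2 | intermediate
16 | (3S)-3-{[tert-butyl(dimethyl)silyl]oxy}-4-methylidenecyclohexan-1-one | O=C1CCC(=C)[C@@H](O[Si](C)(C)C(C)(C)C)C1 | intermediate
17 | (1S,3S)-3-{[tert-butyl(dimethyl)silyl]oxy}-1-ethynyl-4-methylidenecyclohexan-1-ol | C#C[C@]1(O)CCC(=C)[C@@H](O[Si](C)(C)C(C)(C)C)C1 | intermediate
18 | (1S,3S)-1-ethynyl-4-methylidenecyclohexane-1,3-diol | C#C[C@]1(O)CCC(=C)[C@@H](O)C1 | intermediate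
19 | (1S,3R)-3-chloro-1-ethynyl-4-methylidenecyclohexan-1-ol | C#C[C@]1(O)CCC(=C)[C@H](Cl)C1 | intermediate
20 | (1S,3R,4R)-4-bromo-3-chloro-1-ethynyl-4-methylcyclohexan-1-ol | C#C[C@]1(O)CC[C@@](C)(Br)[C@H](Cl)C1 | intermediate
21 | 2-methylprop-2-enal | C=C(C)C=O | starting material
22 | 2-methylpenta-1,4-dien-3-ol (racemic) | C=CC(O)C(C)=C | intermediate
23 | 6-[(1S,3R,4R)-4-bromo-3-chloro-1-hydroxy-4-methylcyclohexyl]-2-methylhepta-1,6-dien-3-one | C=C(C)C(=O)CCC(=C)[C@]1(O)CC[C@@](C)(Br)[C@H](Cl)C1 | intermediate
24 | (1S,3R,4R)-4-bromo-3-chloro-1-[(5R)-5-hydroxy-6-methylhepta-1,6-dien-2-yl]-4-methylcyclohexan-1-ol | C=C(C)[C@H](O)CCC(=C)[C@]1(O)CC[C@@](C)(Br)[C@H](Cl)C1 | target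

**Step count and risks**

Total step count: 13. Longest linear sequence: 11 steps (steps 2, 3, 4, 5, 6, 7, 8, 9, 10, 12 and 13).

Steps most likely to fail:

Step 4 (Proposed new method). The relay may be diverted: the alkoxide may close a five-membered ether on the chloride before the silyl group has moved, the carbanion may be quenched before ring closure, or the vinyllithium may cyclise on its own chloride. The fallback makes the two bonds in separate, known operations. It sets out from 5, isolated after the first alkylation of step 2, and from 2. Acid hydrolysis of 5 (1 M HCl, THF) gives 2-(1,3-dithian-2-yl)acetaldehyde F1. Addition of vinyllithium 8 (from 2 and t-BuLi at −78 °C) with aqueous quench gives 5-chloro-1-(1,3-dithian-2-yl)-3-methylidenepentan-2-ol F2, which holds the C3–C4 bond. Silylation (TMSCl, imidazole) gives {[5-chloro-1-(1,3-dithian-2-yl)-3-methylidenepentan-2-yl]oxy}trimethylsilane F3. Lithiation of the dithiane with n-BuLi in THF–HMPA and intramolecular Corey–Seebach alkylation by the chloride close the C1–C6 bond to give 11, and acidic work-up returns the route at 12.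

Step 10. Bromide may be captured without facial control if the chlorine does not bridge, and the acid may ionise the allylic chloride or the propargylic alcohol. The fallback replaces the ionic addition by a radical Markovnikov hydrobromination through hydrogen-atom transfer (Co(acac)2 as catalyst, tert-butyl hydroperoxide, triethylsilane, p-toluenesulfonyl bromide, 1-propanol). The tertiary C4 radical should take bromine from the sulfonyl bromide axially and anti to the C3 chlorine, under non-acidic conditions. It sets out from 19 and comes back at 20 without any new compound.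

Step 9. The allylic activation may lead to transposition (chloride on the exocyclic carbon) or to ionisation with loss of configuration at C3. The fallback removes the allylic character before chlorine is introduced and also replaces step 10; it sets out from 18 and comes back at 20.
- Hydroxyl-directed epoxidation of the exocyclic alkene (VO(acac)2 as catalyst, tert-butyl hydroperoxide, CH2Cl2) gives (3S,4S,6S)-6-ethynyl-1-oxaspiro[2.5]octane-4,6-diol F4, with the epoxide oxygen syn to both hydroxyls.
- Hydride opening at the CH2 terminus (LiBHEt3, THF, 0 °C) gives (1S,3S,4R)-1-ethynyl-4-methylcyclohexane-1,3,4-triol F5, which fixes the C4 methyl group.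
- Triphenylphosphine and hexachloroacetone replace the only secondary hydroxyl, now non-allylic, with inversion to give (1S,3R,4R)-3-chloro-1-ethynyl-4-methylcyclohexane-1,4-diol F6.
- HBr in CH2Cl2 at −40 °C ionises the tertiary C4 hydroxyl with anchimeric assistance by the anti chlorine, so that bromide should return on the same face (retention) to give 20.

Further compounds
F1 | step 4 | 2-(1,3-dithian-2-yl)acetaldehyde | O=CCC1SCCCS1
F2 | step 4 | 5-chloro-1-(1,3-dithian-2-yl)-3-methylidenepentan-2-ol (racemic) | C=C(CCCl)C(O)CC1SCCCS1
F3 | step 4 | {[5-chloro-1-(1,3-dithian-2-yl)-3-methylidenepentan-2-yl]oxy}trimethylsilane (racemic) | C=C(CCCl)C(O[Si](C)(C)C)CC1SCCCS1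
F4 | step 9 | (3S,4S,6S)-6-ethynyl-1-oxaspiro[2.5]octane-4,6-diol | C#C[C@]1(O)CC[C@]2(CO2)[C@@H](O)C1
F5 | step 9 | (1S,3S,4R)-1-ethynyl-4-methylcyclohexane-1,3,4-triol | C#C[C@]1(O)CC[C@@](C)(O)[C@@H](O)C1
F6 | step 9 | (1S,3R,4R)-3-chloro-1-ethynyl-4-methylcyclohexane-1,4-diol | C#C[C@]1(O)CC[C@@](C)(O)[C@H](Cl)C1
F0 | step 10 | none | none
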